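## Structural features

The target is a depside: two benzene rings joined only by an aryl ester, ring A being a 4-hydroxy-2-methoxy-6-propylbenzoyl unit and ring B a 2,4-dihydroxy-6-propylbenzoic acid. The ester oxygen sits on C3 of ring B, the carbon between the hydroxyl-bearing C2 and C4, so ring B is 1,2,3-trioxygenated with the acyl group on the middle oxygen. The target has no stereocentre; the only ones met on the route are the adjacent C1 and C6 of a reduced ring B, which are held trans and disappear on aromatisation. Three groups are fragile: the aryl ester, which base or nucleophilic solvents can cleave or shift to a neighbouring phenol oxygen, the 2,4-dihydroxybenzoic acid of ring B, which loses CO2 on heating or in strong acid, and the free phenols, which oxidise easily. The real difficulty is the ester itself: its acyl carbon is shielded by the ortho methoxy and propyl groups, and its oxygen is flanked on both sides and must be told apart from two other oxygens on ring B. A lesser problem is placing the methyl group on O2 and not on O4 of ring A. The key step exploits the fact that C3 of ring B, at the dihydro level, is C2 of a cyclohexane-1,3-dione: that one carbon between two carbonyls accepts a diazo group selectively and then, as a carbenoid, a carboxylate oxygen, while O2 and O4 are still carbonyl oxygens and cannot compete.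

## Logic of the disconnections

14 to 13: the two O–CH2Ph bonds are cut, one at the ring B carboxyl and one at O4 of ring A. The free acid decarboxylates readily and the depside ester does not tolerate base, so both acidic groups are masked by groups that leave together under neutral conditions. The gain is a single mild final step. The demand is a hydrogenolysis at room temperature in a non-nucleophilic solvent.

13 to 12: no skeletal bond is cut; two hydrogens are added back at C1 and C6 of ring B. At this oxidation level ring B is a cyclohexane-1,3-dione and C3 is its one doubly activated carbon, so the three oxygens of ring B become distinguishable. The gain is that the regiochemistry of ring B reduces to enolate chemistry. The forward step must remove exactly two hydrogens from an enolised acyloxydione without touching the benzyl groups or shifting the acyl group; the C1/C6 configuration needs no control.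

12 to 5 and 11: the bond cut is C3–O, between ring B and the carboxylate oxygen, not the usual acyl C–O bond. An acyl–O cut would make a 2,6-disubstituted acyl donor meet a doubly flanked oxygen nucleophile, whereas the C3–O cut lets the carboxylate oxygen act as the nucleophile toward an electrophilic C3. The gain is a convergent union of two fragments of similar size. The demand is that C3 be turned into an electrophile (a metal carbenoid from a diazo group) that prefers O–H insertion over its other pathways.

5 to 4: the C3=N2 bond is cut. The diazo group is the handle that makes C3 a carbenoid, and it goes onto the most acidic carbon of the ring without a directing group. The gain is that 4 carries no heteroatom at C3 and lies one step from commercial materials. The demand is transfer to the C3 methylene and not to C1, which the difference in acidity and the single hydrogen at C1 should secure.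

4 to 1 and 2, through 3: the C2–C3 bond (Claisen) and the C1–C6 bond (Michael) are cut. The 1,3-dione and the 1,5-dicarbonyl relationship point to a doubly activated Michael donor and an enone; 2 brings the propyl group and C3 to C6, and 1 brings C1, C2 and the ester. The gain is the whole ring B skeleton in one operation from two commercial compounds. The demand is an alkoxide matched to the benzyl ester and a cold acidic work-up that avoids decarboxylation.

11 to 10: the carboxyl C–OH bond is cut, a change of oxidation level only. An aldehyde is what electrophilic formylation delivers, and its carbonyl group tells the two phenols apart in the steps before. The gain is that no hindered ester has to be hydrolysed to reach the acid. The demand is an oxidant that spares the electron-rich ring and the benzyl ether.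

10 to 9: the O–CH3 bond at O2 is cut. The chelated 2-OH is the less reactive phenol and is best alkylated when it is the only one left. The gain is that the forward step needs no selectivity. The demand is a base strong enough to break the hydrogen bond to the aldehyde.

9 to 8: the O–CH2Ph bond at O4 is cut. The 4-OH is the more acidic and the unhindered phenol, so it can be addressed first. The gain is that 8 carries no protecting group at all. The demand is a weak base and one equivalent of halide, so that the chelated 2-OH stays free.

8 to 6, through 7: the aryl–CHO bond is cut. The position para to one hydroxyl and ortho to the other is the natural site of electrophilic attack on the resorcinol. The gain is that 6 is commercial and already has the carbon skeleton and oxygen pattern of ring A. The demand is formylation at C4 of the resorcinol and not at C2 between the hydroxyls.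

## Other disconnections considered

Alternative 1: The cut is the C1–C6 bond of ring A, so ring A is grown from a linear tetraketide chain that is already esterified to O3 of ring B.
- Forward step: the phenol benzyl 2,4-bis(benzyloxy)-3-hydroxy-6-propylbenzoate A3 would be acylated with an unhindered, activated tetraketide chain to give benzyl 2,4-bis(benzyloxy)-6-propyl-3-[(3,5,7-trioxodecanoyl)oxy]benzoate A2. A mild base would make C2 of the chain attack the C7 ketone, and acid would dehydrate the aldol to benzyl 2,4-bis(benzyloxy)-3-[(2,4-dihydroxy-6-propylbenzoyl)oxy]-6-propylbenzoate A1.
- In favour: the ester is made before ring A exists, so the shielded acyl carbon is avoided as completely as in the chosen plan; on this point the two are equal. Aromatisation is by dehydration alone and needs no oxidant, which is better than step 8.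
- Against, structure: A1 has free hydroxyls at both C2 and C4 of ring A, and the target needs methyl on O2, the chelated and less reactive one. Reaching 14 from A1 would need protection of O4, methylation under base beside a base-labile depside, and then hydrogenolysis. A3 is itself a 1,2,3-trioxygenated arene with only the middle hydroxyl free and is not trivial to make.
- Against, mechanism: the aryl ester of A2 is an activated leaving group next to a 1,3-diketone. The C5 enol oxygen can close onto the ester carbonyl in a six-membered lactonisation and expel A3, in competition with the wanted C-aldol.
- Step economy: at least three steps follow the key step, against two in the chosen plan, and A3 and the tetraketide chain must be made first.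

Alternative 2: The cut is the C5–C6 and C3–C4 bonds of ring A, which is assembled from a 2-pyrone and a two-carbon ketene equivalent.
- Forward step: methyl 4-methoxy-2-oxo-6-propyl-2H-pyran-5-carboxylate A5 and 1,1-bis(trimethylsilyloxy)ethene A6 would undergo a (4+2) cycloaddition of inverse electron demand, the CH2 carbon of A6 bonding to the propyl-bearing carbon of A5. The bridged adduct would lose CO2 and trimethylsilanol and give, after desilylation, methyl 4-hydroxy-2-methoxy-6-propylbenzoate A4.
- In favour: the methoxy and hydroxyl groups of ring A are placed by construction, with no site-selective alkylation; this is better than step 4 of the chosen plan. No oxidant is needed, A6 is a simple two-carbon partner, and the regiochemistry follows the polarisation of both partners.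
- Against, structure: the step builds only ring A. The depside bond and the three oxygens of ring B, which are the hard part, are untouched, so the O–H insertion or an equivalent is still needed. A4 is the methyl ester of a 2,6-disubstituted benzoic acid and must be O-benzylated and then saponified under forcing conditions to reach 11.
- Against, mechanism: the 4-methoxy group donates into the pyrone and should make A5 a weaker electron-poor diene.
- Step economy: A5 needs several steps of its own, so the way to 11 is longer than the four classical steps from 6.

Alternative 3: The cut is the C1–C2 and C5–C6 bonds of ring B, which is made by cycloaddition of a diene that already carries the ester.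
- Forward step: 1-methoxy-1,3-bis[(trimethylsilyl)oxy]buta-1,3-dien-2-yl 4-(benzyloxy)-2-methoxy-6-propylbenzoate A8 would add to benzyl hex-2-ynoate A9, its CH2 terminus bonding to the propyl-bearing alkyne carbon. Loss of methanol and of the silyl groups would give benzyl 3-{[4-(benzyloxy)-2-methoxy-6-propylbenzoyl]oxy}-2,4-dihydroxy-6-propylbenzoate A7. A7 is the same compound as 13, so this plan would join the chosen route just before step 9.
- In favour: the position of the ester oxygen is fixed by C2 of the diene, a certainty equal to that of the diazo carbon. Ring B is formed aromatic, so no dehydrogenation is needed, which is better than the chosen plan after the key step. The ester link of the diene precursor can be made by alkylating the carboxylate of 11 with methyl 2-chloro-3-oxobutanoate A10, so the hindered acid again reacts through oxygen; this is equal in logic.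
- Against, structure: A8 is a tetra-oxygenated, moisture-sensitive diene. Its preparation needs two enol silylations, the second with a strong base beside an acyloxy group that can migrate to the enolate oxygen.
- Against, mechanism: A9 is an internal alkynoate with a beta-alkyl group and a sluggish dienophile. The heating it needs invites diene decomposition and silyl or acyl transfer, so the step is less controllable than a catalytic carbenoid reaction near room temperature.
- Step economy: the total count is roughly equal, but the risk sits in a labile intermediate rather than in robust, isolable compounds such as 4, 5 and 11.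

Key step: step 7

Assumption: the target is achiral, so 3, 4, 5 and 12 are taken as racemates, and the SMILES of 4, 5 and 12 show the (1S,6R) enantiomer of the trans pair as a stand-in for the racemate.

## Route

Step 1
Reactants: 1 dibenzyl malonate; 2 (E)-hept-3-en-2-one
Product: 4 benzyl trans-2,4-dioxo-6-propylcyclohexane-1-carboxylate (racemic), via Michael adduct 3 (not isolated)
Conditions: NaH (1.1 equiv), BnOH (1.2 equiv), THF, 0 °C; add 1, then 2, 0 °C to reflux; 1 M HCl, 0 °C
Reagents that add atoms: none
Why: Tandem Michael addition and Claisen (Dieckmann-type) condensation: NaOBn adds the malonate to the enone to give 3, the methyl ketone enolate closes onto one benzyl ester, and the acidic dione enolate is the thermodynamic sink, while benzyloxide makes ester exchange degenerate. C6 forms as a racemate in the conjugate addition and the epimerisable C1 settles trans to the propyl group under the equilibrating conditions; both centres are erased in step 8.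

Step 2
Reactants: 4 benzyl trans-2,4-dioxo-6-propylcyclohexane-1-carboxylate
Product: 5 benzyl trans-3-diazo-2,4-dioxo-6-propylcyclohexane-1-carboxylate (racemic)
Conditions: 4-acetamidobenzenesulfonyl azide (1.05 equiv), Et3N (1.2 equiv), MeCN, 0 °C to rt
Reagents that add atoms: 4-acetamidobenzenesulfonyl azide, CC(=O)Nc1ccc(cc1)S(=O)(=O)N=[N+]=[N-]
Why: Regitz diazo transfer: the C3 methylene between the two ketones is by far the most acidic carbon and the only doubly activated CH2, so the sulfonyl azide delivers N2 there, while C1 has a single hydrogen and cannot become a diazo carbon. The trans C1/C6 relationship is thermodynamic and is kept.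

Step 3
Reactants: 6 5-propylbenzene-1,3-diol
Product: 8 2,4-dihydroxy-6-propylbenzaldehyde, via aryl iminium chloride 7 (not isolated)
Conditions: POCl3 (1.2 equiv), DMF, 0 °C to rt; then H2O, 50 °C
Reagents that add atoms: N,N-dimethylformamide, CN(C)C=O; water, O
Why: Vilsmeier–Haack formylation: the chloroiminium ion attacks the resorcinol para to one hydroxyl and ortho to the other, the usual site for 5-alkylresorcinols, in preference to C2 between the hydroxyls. Aqueous hydrolysis of iminium salt 7 releases the aldehyde.

Step 4
Reactants: 8 2,4-dihydroxy-6-propylbenzaldehyde
Product: 9 4-(benzyloxy)-2-hydroxy-6-propylbenzaldehyde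
Conditions: BnBr (1.05 equiv), NaHCO3 (1.5 equiv), KI (cat.), MeCN, 70 °C
Reagents that add atoms: benzyl bromide, BrCc1ccccc1
Why: Williamson etherification under a weak base: the 4-OH, para to the formyl group, is the more acidic and is unhindered, whereas the 2-OH is locked in a hydrogen bond to the aldehyde, so one equivalent of halide should alkylate O4 selectively.

Step 5
Reactants: 9 4-(benzyloxy)-2-hydroxy-6-propylbenzaldehyde
Product: 10 4-(benzyloxy)-2-methoxy-6-propylbenzaldehyde
Conditions: MeI (2 equiv), K2CO3 (2 equiv), DMF, 40 °C
Reagents that add atoms: iodomethane, CI
Why: Williamson methylation of the chelated phenol with the stronger base K2CO3 in a dipolar solvent; only one hydroxyl is left, so no selectivity is required.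

Step 6
Reactants: 10 4-(benzyloxy)-2-methoxy-6-propylbenzaldehyde
Product: 11 4-(benzyloxy)-2-methoxy-6-propylbenzoic acid
Conditions: NaClO2, NaH2PO4, 2-methylbut-2-ene, t-BuOH/H2O, 0 °C to rt
Reagents that add atoms: sodium chlorite, [Na+].[O-]Cl=O
Why: Pinnick oxidation turns the hindered, electron-rich aldehyde into the acid under mildly acidic conditions that leave the benzyl ether alone. The alkene scavenger traps HOCl, which would otherwise chlorinate the activated ring.

Step 7
Reactants: 5 benzyl trans-3-diazo-2,4-dioxo-6-propylcyclohexane-1-carboxylate; 11 4-(benzyloxy)-2-methoxy-6-propylbenzoic acid
Product: 12 benzyl trans-3-{[4-(benzyloxy)-2-methoxy-6-propylbenzoyl]oxy}-2-hydroxy-4-oxo-6-propylcyclohex-2-ene-1-carboxylate (racemic, enol form)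
Conditions: Rh2(OAc)4 (2 mol %), 11 (1.5 equiv), 4 Å sieves, CH2Cl2, dark, slow addition of 5, rt to 40 °C
Reagents that add atoms: none
Why: Rh2(OAc)4 binds the diazo carbon at an axial site of one divalent rhodium centre and expels N2 to give a carbenoid at C3 that the two flanking carbonyl groups make strongly electrophilic. The hydroxyl oxygen of 11 adds to this carbon to form an oxonium ylide, and a 1,2-proton shift with release of the catalyst gives the 2-acyloxy-1,3-dione, which settles as the hydrogen-bonded enol 12. The closest known reaction type is the dirhodium tetracarboxylate catalysed O–H insertion of carboxylic acids into 2-diazo-1,3-dicarbonyl compounds. No ring is closed and no stereocentre is created: the one new bond is C3–O, C3 ends sp2 in the enol, and the trans C1/C6 pair is carried through unchanged. Regiochemistry needs no control, because the diazo carbon is the only carbenoid site, and this puts the ester oxygen on the middle carbon of the later 2,3,4-trioxygenated ring. The selectivity needed is O–H insertion over Wolff ring contraction, attack on the electron-rich arene of 11 and carbene dimerisation; a low temperature, exclusion of light, a non-aromatic solvent, the acid in excess and slow addition of 5 all favour the bimolecular O–H pathway. Steric hindrance does not interfere, because 11 reacts through its oxygen, away from the carbonyl carbon shielded by the ortho methoxy and propyl groups, and the same shielding should hold back a later 1,2-acyl shift to the neighbouring enol oxygen.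

Step 8
Reactants: 12 benzyl trans-3-{[4-(benzyloxy)-2-methoxy-6-propylbenzoyl]oxy}-2-hydroxy-4-oxo-6-propylcyclohex-2-ene-1-carboxylate
Product: 13 benzyl 3-{[4-(benzyloxy)-2-methoxy-6-propylbenzoyl]oxy}-2,4-dihydroxy-6-propylbenzoate
Conditions: DDQ (1.2 equiv), 1,4-dioxane, 60–80 °C; then aq. NaHCO3 wash
Reagents that add atoms: none
Why: Dehydrogenative aromatisation of a 4-alkoxycarbonylcyclohexane-1,3-dione to a 2,4-dihydroxybenzoate: DDQ takes a hydride from C6 of the enolised dione and enolisation through C1 gives the aromatic tautomer, where the gain in aromaticity stops the oxidation. The central dione carbon is blocked by the acyloxy group, so addition of the enol to the quinone is disfavoured, and the aryl benzyl ether and the ring A propyl group (meta to both alkoxy groups) are not activated toward DDQ. Both stereocentres disappear here.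

Step 9
Reactants: 13 benzyl 3-{[4-(benzyloxy)-2-methoxy-6-propylbenzoyl]oxy}-2,4-dihydroxy-6-propylbenzoate
Product: 14 2,4-dihydroxy-3-[(4-hydroxy-2-methoxy-6-propylbenzoyl)oxy]-6-propylbenzoic acid
Conditions: H2 (1 atm), Pd/C (10 wt %), EtOAc, rt
Reagents that add atoms: none
Why: Catalytic hydrogenolysis cleaves the benzyl ester and the benzyl ether in one neutral operation; the aryl ester, the methyl ether and the arenes are inert. A non-nucleophilic solvent and room temperature avoid transesterification of the depside and decarboxylation of the 2,4-dihydroxybenzoic acid.

## Compound list

1 | dibenzyl malonate | O=C(CC(=O)OCc1ccccc1)OCc1ccccc1 | starting material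
2 | (E)-hept-3-en-2-one | CCC/C=C/C(C)=O | starting material
3 | dibenzyl 2-(2-oxoheptan-4-yl)propanedioate (racemic Michael adduct, not isolated) | CCCC(CC(C)=O)C(C(=O)OCc1ccccc1)C(=O)OCc1ccccc1 | intermediate
4 | benzyl trans-2,4-dioxo-6-propylcyclohexane-1-carboxylate (racemic, largely enolised) | CCC[C@@H]1CC(=O)CC(=O)[C@H]1C(=O)OCc1ccccc1 | intermediate
5 | benzyl trans-3-diazo-2,4-dioxo-6-propylcyclohexane-1-carboxylate (racemic) | CCC[C@@H]1CC(=O)C(=[N+]=[N-])C(=O)[C@H]1C(=O)OCc1ccccc1 | intermediate
6 | 5-propylbenzene-1,3-diol | CCCc1cc(O)cc(O)c1 | starting material
7 | [(2,4-dihydroxy-6-propylphenyl)methylidene]dimethylammonium chloride (not isolated) | CCCc1cc(O)cc(O)c1C=[N+](C)C.[Cl-] | intermediate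
8 | 2,4-dihydroxy-6-propylbenzaldehyde | CCCc1cc(O)cc(O)c1C=O | intermediate
9 | 4-(benzyloxy)-2-hydroxy-6-propylbenzaldehyde | CCCc1cc(OCc2ccccc2)cc(O)c1C=O | intermediate
10 | 4-(benzyloxy)-2-methoxy-6-propylbenzaldehyde | CCCc1cc(OCc2ccccc2)cc(OC)c1C=O | intermediate
11 | 4-(benzyloxy)-2-methoxy-6-propylbenzoic acid | CCCc1cc(OCc2ccccc2)cc(OC)c1C(=O)O | intermediate
12 | benzyl trans-3-{[4-(benzyloxy)-2-methoxy-6-propylbenzoyl]oxy}-2-hydroxy-4-oxo-6-propylcyclohex-2-ene-1-carboxylate (racemic, enol form) | CCC[C@@H]1CC(=O)C(OC(=O)c2c(CCC)cc(OCc3ccccc3)cc2OC)=C(O)[C@H]1C(=O)OCc1ccccc1 | intermediate
13 | benzyl 3-{[4-(benzyloxy)-2-methoxy-6-propylbenzoyl]oxy}-2,4-dihydroxy-6-propylbenzoate | CCCc1cc(O)c(OC(=O)c2c(CCC)cc(OCc3ccccc3)cc2OC)c(O)c1C(=O)OCc1ccccc1 | intermediate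
14 | 2,4-dihydroxy-3-[(4-hydroxy-2-methoxy-6-propylbenzoyl)oxy]-6-propylbenzoic acid | CCCc1cc(O)cc(OC)c1C(=O)Oc1c(O)cc(CCC)c(C(=O)O)c1O | target

## Step count and least certain steps

Total: 9 steps. Longest linear sequence: 7 steps (steps 3 to 9, from 6 to 14); the ring B branch adds steps 1 and 2.

**Step 7 (key step).** The carbenoid may be diverted: Wolff ring contraction, attack on the dialkoxyarene of 11, or insertion into adventitious water. Loss of nitrogen from the doubly stabilised diazo compound may also be slow near room temperature, and the acyl group may shift to the neighbouring enol oxygen of the product. The fallback sets out from 4 and 11 and comes back at 12. 4 is treated with PhI(OAc)2 and Na2CO3 (CH2Cl2/H2O, 0 °C) to give the phenyliodonium ylide, benzyl trans-2,4-dioxo-3-(phenyl-λ3-iodanylidene)-6-propylcyclohexane-1-carboxylate F1. Warming F1 with 11 in CH2Cl2 should protonate the ylide carbon to an alkyl(phenyl)iodonium carboxylate, and ligand coupling with loss of iodobenzene should give 12 without a diazo compound or a metal carbenoid.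

**Step 8.** Hydride abstraction may stall or run past the resorcinol stage, the enol may add to the quinone, or the benzyl ether may be partly lost by oxidation. The fallback sets out from 12 and comes back at 14. 12 is treated with an excess of CuBr2 and LiBr in MeCN: bromination, loss of HBr to the arene, then nuclear bromination at the one free position of the new resorcinol. This should give benzyl 5-bromo-3-{[4-(benzyloxy)-2-methoxy-6-propylbenzoyl]oxy}-2,4-dihydroxy-6-propylbenzoate F2. Hydrogenation of F2 over Pd/C with NaOAc in EtOAc then removes the bromine together with both benzyl groups and should give 14 directly. Any bromine that entered ring A would be stripped in the same operation.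

**Step 4.** Site selectivity may be lost through double benzylation or alkylation at O2, because both phenols are nucleophilic once deprotonated. The fallback sets out from 8 and comes back at 9. Exhaustive benzylation (BnBr, K2CO3, DMF) gives 2,4-bis(benzyloxy)-6-propylbenzaldehyde F3. MgBr2·OEt2 in toluene/Et2O then cleaves only the benzyl ether of F3 that stands ortho to the formyl group, through a six-membered magnesium chelate, and should give 9.

**Step 1.** Ring closure may be incomplete, or retro-Michael cleavage may occur under the reversible alkoxide conditions; ester hydrolysis with decarboxylation may occur during acidification. The fallback sets out from 1 and 2 and comes back at 4, with the cascade divided into two operations. The conjugate addition is run with a catalytic base (K2CO3 with Bu4NBr, toluene, rt) and 3 is isolated. Purified 3 is then closed irreversibly with KOtBu in THF at 0 °C, a hindered base that does not exchange the esters. This fallback makes no compound outside the compound list and is entered below as F0.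

## Further compounds

F1 | step 7 | benzyl trans-2,4-dioxo-3-(phenyl-λ3-iodanylidene)-6-propylcyclohexane-1-carboxylate (racemic) | CCC[C@@H]1CC(=O)[C-]([I+]c2ccccc2)C(=O)[C@H]1C(=O)OCc1ccccc1
F2 | step 8 | benzyl 5-bromo-3-{[4-(benzyloxy)-2-methoxy-6-propylbenzoyl]oxy}-2,4-dihydroxy-6-propylbenzoate | CCCc1c(Br)c(O)c(OC(=O)c2c(CCC)cc(OCc3ccccc3)cc2OC)c(O)c1C(=O)OCc1ccccc1
F3 | step 4 | 2,4-bis(benzyloxy)-6-propylbenzaldehyde | CCCc1cc(OCc2ccccc2)cc(OCc2ccccc2)c1C=O
F0 | step 1 | none | none
A1 | alternative 1 | benzyl 2,4-bis(benzyloxy)-3-[(2,4-dihydroxy-6-propylbenzoyl)oxy]-6-propylbenzoate | CCCc1cc(O)cc(O)c1C(=O)Oc1c(OCc2ccccc2)cc(CCC)c(C(=O)OCc2ccccc2)c1OCc1ccccc1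
A2 | alternative 1 | benzyl 2,4-bis(benzyloxy)-6-propyl-3-[(3,5,7-trioxodecanoyl)oxy]benzoate | CCCC(=O)CC(=O)CC(=O)CC(=O)Oc1c(OCc2ccccc2)cc(CCC)c(C(=O)OCc2ccccc2)c1OCc1ccccc1
A3 | alternative 1 | benzyl 2,4-bis(benzyloxy)-3-hydroxy-6-propylbenzoate | CCCc1cc(OCc2ccccc2)c(O)c(OCc2ccccc2)c1C(=O)OCc1ccccc1
A4 | alternative 2 | methyl 4-hydroxy-2-methoxy-6-propylbenzoate | CCCc1cc(O)cc(OC)c1C(=O)OC
A5 | alternative 2 | methyl 4-methoxy-2-oxo-6-propyl-2H-pyran-5-carboxylate | CCCC1=C(C(=O)OC)C(OC)=CC(=O)O1
A6 | alternative 2 | 1,1-bis(trimethylsilyloxy)ethene | C=C(O[Si](C)(C)C)O[Si](C)(C)C
A7 | alternative 3 | benzyl 3-{[4-(benzyloxy)-2-methoxy-6-propylbenzoyl]oxy}-2,4-dihydroxy-6-propylbenzoate | CCCc1cc(O)c(OC(=O)c2c(CCC)cc(OCc3ccccc3)cc2OC)c(O)c1C(=O)OCc1ccccc1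
A8 | alternative 3 | 1-methoxy-1,3-bis[(trimethylsilyl)oxy]buta-1,3-dien-2-yl 4-(benzyloxy)-2-methoxy-6-propylbenzoate | C=C(O[Si](C)(C)C)C(OC(=O)c1c(CCC)cc(OCc2ccccc2)cc1OC)=C(OC)O[Si](C)(C)C
A9 | alternative 3 | benzyl hex-2-ynoate | CCCC#CC(=O)OCc1ccccc1
A10 | alternative 3 | methyl 2-chloro-3-oxobutanoate | CC(=O)C(Cl)C(=O)OC
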